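The side chain is cut at C4'–C5', where a methine bearing a methyl group (C4') meets the unbranched methylene run C5'–C7'. This CH(CH3)–CH2 motif is the retron of alkene carboalumination followed by protonolysis. Both halves therefore become plain terminal alkenes. One is an (S)-2-methyl-2-(pent-4-enyl)-2H-chromene with the benzene and pyran rings complete and the phenol silylated. The other is (R)-4,8-dimethylnon-1-ene from citronellal. In one pot the nonene is hydroaluminated and its alkyl group is added across the pentenyl double bond under a chiral zirconocene. Protonolysis turns the former =CH2 into the C4' methyl. The 1,2-disubstituted C3=C4 bond of the pyran ring stays inert. One operation thus forms C4'–C5', sets C4' and creates its methyl branch.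

Key step: step 8

Assumption: the sense of induction of the chiral Lewis base (step 4) and of the zirconocene (step 8) is assigned by analogy with the usual facial preference of each catalyst family. Both exist as either antipode, and the antipode would be taken if the sense proved opposite.
Numbering: chromene locants run O1–C8a, and side-chain carbons C1'–C13' are counted from C2. The target SMILES corresponds to (2S,4'R,8'R).

Step 1
Reactants: 1 hept-1-en-6-yne
Product: 4 (2E)-3-methylocta-2,7-dien-1-ol, via alkenyl(dimethyl)alane 2 (not isolated), via lithium alkenylalanate 3 (not isolated)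
Conditions: Me3Al (2 equiv), Cp2ZrCl2 (0.2 equiv), CH2Cl2, 0 °C to rt; volatiles off; n-BuLi (1 equiv), hexane/THF, −78 to 0 °C; (CH2O)n, rt; aq HCl
Reagents that add atoms: trimethylaluminium C[Al](C)C; paraformaldehyde, counted as formaldehyde C=O
Why: Zirconium-catalysed carboalumination (syn-methylalumination) of the terminal alkyne is much faster than that of the remote 1-alkene and fixes the E geometry, and the alanate made with n-BuLi is hydroxymethylated by formaldehyde with retention of that geometry.

Step 2
Reactants: 4 (2E)-3-methylocta-2,7-dien-1-ol; 5 2,5-dimethylbenzene-1,4-diol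
Product: 6 2-[(2E)-3-methylocta-2,7-dien-1-yl]-3,6-dimethylbenzene-1,4-diol
Conditions: 5 (3 equiv), BF3·OEt2 (0.3 equiv), 1,4-dioxane, rt, N2
Reagents that add atoms: none
Why: Friedel–Crafts allylation, in which the BF3-activated allylic alcohol reacts at its primary terminus as a geometry-retaining (E)-allyl cation and the two free ring positions of symmetric 5 are equivalent, so that excess 5 should give a single mono-allylated regioisomer.

Step 3
Reactants: 6 2-[(2E)-3-methylocta-2,7-dien-1-yl]-3,6-dimethylbenzene-1,4-diol
Product: 7 4-{[tert-butyl(dimethyl)silyl]oxy}-3,6-dimethyl-2-[(2E)-3-methylocta-2,7-dien-1-yl]phenol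
Conditions: TBSCl (1.0 equiv), imidazole, CH2Cl2/DMF, 0 °C
Reagents that add atoms: tert-butyldimethylsilyl chloride CC(C)(C)[Si](C)(C)Cl
Why: Sterically controlled silyl ether formation, since the C4 hydroxyl has only one ortho substituent whereas the C1 hydroxyl is flanked by the allyl chain and the C6 methyl and stays free as the future O1.

Step 4
Reactants: 7 4-{[tert-butyl(dimethyl)silyl]oxy}-3,6-dimethyl-2-[(2E)-3-methylocta-2,7-dien-1-yl]phenol
Product: 8 tert-butyl(dimethyl){[(2S,3R)-2,5,8-trimethyl-2-(pent-4-en-1-yl)-3-(phenylsulfanyl)-3,4-dihydro-2H-chromen-6-yl]oxy}silane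
Conditions: N-(phenylthio)phthalimide (1.1 equiv), (S)-BINAM-derived diisopropylamino selenophosphoramide (10 mol%), MsOH (0.25 equiv), CH2Cl2, −20 °C
Reagents that add atoms: N-(phenylthio)phthalimide O=C1c2ccccc2C(=O)N1Sc1ccccc1
Why: Lewis-base-catalysed enantioselective sulfenofunctionalisation, in which the chiral selenophosphoramide transfers PhS+ to one face of the electron-rich trisubstituted alkene (the monosubstituted one is far less nucleophilic) and the configurationally stable thiiranium ion is opened anti by the phenol at its tertiary carbon in a 6-endo Markovnikov mode, so that catalyst face selection together with the E geometry sets C2 as S and C3 as R (sulfur cis to the C2 methyl).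

Step 5
Reactants: 8 tert-butyl(dimethyl){[(2S,3R)-2,5,8-trimethyl-2-(pent-4-en-1-yl)-3-(phenylsulfanyl)-3,4-dihydro-2H-chromen-6-yl]oxy}silane
Product: 10 tert-butyl(dimethyl){[(2S)-2,5,8-trimethyl-2-(pent-4-en-1-yl)-2H-chromen-6-yl]oxy}silane, via C3 phenyl sulfoxide 9 (not isolated)
Conditions: mCPBA (1.0 equiv), CH2Cl2, −78 °C; aq NaHCO3 wash; then toluene, solid NaHCO3, 100 °C
Reagents that add atoms: none
Why: Chemoselective sulfide-to-sulfoxide oxidation followed by thermal syn-elimination (sulfoxide pyrolysis), which can only run towards the benzylic C4–H because C2 is quaternary, installs the C3=C4 bond and leaves C2 untouched.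

Step 6
Reactants: 11 (R)-citronellal, (3R)-3,7-dimethyloct-6-enal
Product: 12 (3R)-3,7-dimethyloctanal
Conditions: H2 (1 atm), 5% Pd/C, EtOAc, rt
Reagents that add atoms: none
Why: Heterogeneous catalytic hydrogenation over palladium saturates the trisubstituted alkene faster than the aldehyde, and the C3 stereocentre (the future C8'), which is not alpha to the carbonyl, is not touched.

Step 7
Reactants: 12 (3R)-3,7-dimethyloctanal
Product: 13 (4R)-4,8-dimethylnon-1-ene
Conditions: MePPh3Br, KOtBu, THF, 0 °C to rt
Reagents that add atoms: methyltriphenylphosphonium bromide C[P+](c1ccccc1)(c1ccccc1)c1ccccc1.[Br-]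
Why: Wittig methylenation with the non-stabilised ylide adds the one carbon that becomes C5', and the beta stereocentre cannot epimerise.

Step 8
Reactants: 13 (4R)-4,8-dimethylnon-1-ene; 10 tert-butyl(dimethyl){[(2S)-2,5,8-trimethyl-2-(pent-4-en-1-yl)-2H-chromen-6-yl]oxy}silane
Product: 16 tert-butyl(dimethyl){[(2S)-2,5,8-trimethyl-2-[(4R,8R)-4,8,12-trimethyltridecyl]-2H-chromen-6-yl]oxy}silane, via dimethylnonyl(diisobutyl)alane 14 (not isolated), via carboalumination adduct 15 (not isolated)
Conditions: 13 (2.1 equiv), iBu2AlH (2.0 equiv), neat, 70 °C; then 10 (1 equiv), (−)-bis(1-neomenthylindenyl)zirconium dichloride (−)-(NMI)2ZrCl2 (5 mol%), isobutylaluminoxane (iBuAlO)n (0.3 equiv), CH2Cl2, 0 °C to rt; then 2 M HCl, 0 °C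
Reagents that add atoms: none
Why: Thermal hydroalumination places aluminium on C1 of 13, the unbranched alkyl group is passed to the cationic chiral zirconocene formed from (−)-(NMI)2ZrCl2 and (iBuAlO)n, the monosubstituted C4'=CH2 alkene of 10 inserts (alkyl to the internal carbon, metal to the terminal carbon), zirconium-to-aluminium exchange gives 15, and protonolysis of its C–Al bond turns the former =CH2 into the C4' methyl group. The closest known reaction type is the hydroalumination/ZACA (zirconium-catalysed asymmetric carboalumination) tandem of two 1-alkenes with protonolytic work-up. No ring is closed. The new C4' stereocentre is controlled by the catalyst alone: the neomenthylindenyl ligands of the (−)-complex expose the alkene face that leads to (R)-2-methylalkanols in methylalumination, and that face maps onto 4'R here, while C2 and C8' are remote spectators. The step needs site selectivity for the terminal alkene, secured because the C3=C4 bond of the pyran ring is 1,2-disubstituted and conjugated and does not insert, and group selectivity on aluminium, secured because the beta-branched isobutyl groups and the beta-branched adduct 15 transfer far more slowly than the linear alkyl of 14. The aryl silyl ether and the hindered O1, flanked by quaternary C2 and the C8 methyl, offer the alane no acidic or strongly coordinating site.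

Step 9
Reactants: 16 tert-butyl(dimethyl){[(2S)-2,5,8-trimethyl-2-[(4R,8R)-4,8,12-trimethyltridecyl]-2H-chromen-6-yl]oxy}silane
Product: 17 (2S)-2,5,8-trimethyl-2-[(4R,8R)-4,8,12-trimethyltridecyl]-2H-chromen-6-ol
Conditions: Et3N·3HF, THF, rt, argon
Reagents that add atoms: none
Why: Fluoride-driven cleavage of the aryl silyl ether under almost neutral conditions frees the C6 phenol without touching the acid- and oxidation-sensitive chromene or any stereocentre.

Compound list
1 | hept-1-en-6-yne | C=CCCCC#C | starting material
2 | [(1E)-2-methylhepta-1,6-dien-1-yl]dimethylalane | C[Al](C)/C=C(\C)CCCC=C | intermediate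
3 | lithium butyl(dimethyl)[(1E)-2-methylhepta-1,6-dien-1-yl]alanate | [Li+].CCCC[Al-](C)(C)/C=C(\C)CCCC=C | intermediate
4 | (2E)-3-methylocta-2,7-dien-1-ol | OC/C=C(\C)CCCC=C | intermediate
5 | 2,5-dimethylbenzene-1,4-diol | Cc1cc(O)c(C)cc1O | starting material
6 | 2-[(2E)-3-methylocta-2,7-dien-1-yl]-3,6-dimethylbenzene-1,4-diol | Cc1cc(O)c(C)c(C/C=C(\C)CCCC=C)c1O | intermediate
7 | 4-{[tert-butyl(dimethyl)silyl]oxy}-3,6-dimethyl-2-[(2E)-3-methylocta-2,7-dien-1-yl]phenol | Cc1cc(O[Si](C)(C)C(C)(C)C)c(C)c(C/C=C(\C)CCCC=C)c1O | intermediate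
8 | tert-butyl(dimethyl){[(2S,3R)-2,5,8-trimethyl-2-(pent-4-en-1-yl)-3-(phenylsulfanyl)-3,4-dihydro-2H-chromen-6-yl]oxy}silane | Cc1cc(O[Si](C)(C)C(C)(C)C)c(C)c2c1O[C@@](C)(CCCC=C)[C@H](Sc3ccccc3)C2 | intermediate
9 | C3 phenyl sulfoxide of 8 (2S,3R; mixture at sulfur) | Cc1cc(O[Si](C)(C)C(C)(C)C)c(C)c2c1O[C@@](C)(CCCC=C)[C@H](S(=O)c3ccccc3)C2 | intermediate
10 | tert-butyl(dimethyl){[(2S)-2,5,8-trimethyl-2-(pent-4-en-1-yl)-2H-chromen-6-yl]oxy}silane | Cc1cc(O[Si](C)(C)C(C)(C)C)c(C)c2c1O[C@@](C)(CCCC=C)C=C2 | intermediate
11 | (R)-citronellal, (3R)-3,7-dimethyloct-6-enal | O=CC[C@H](C)CCC=C(C)C | starting material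
12 | (3R)-3,7-dimethyloctanal | O=CC[C@H](C)CCCC(C)C | intermediate
13 | (4R)-4,8-dimethylnon-1-ene | C=CC[C@H](C)CCCC(C)C | intermediate
14 | [(4R)-4,8-dimethylnonyl]bis(2-methylpropyl)alane | CC(C)C[Al](CC(C)C)CCC[C@H](C)CCCC(C)C | intermediate
15 | carboalumination adduct: compound 16 in which the C4' methyl carbon carries Al(iBu)2 (2S,4'R,8'R) | Cc1cc(O[Si](C)(C)C(C)(C)C)c(C)c2c1O[C@@](C)(CCC[C@H](C[Al](CC(C)C)CC(C)C)CCC[C@H](C)CCCC(C)C)C=C2 | intermediate
16 | tert-butyl(dimethyl){[(2S)-2,5,8-trimethyl-2-[(4R,8R)-4,8,12-trimethyltridecyl]-2H-chromen-6-yl]oxy}silane | Cc1cc(O[Si](C)(C)C(C)(C)C)c(C)c2c1O[C@@](C)(CCC[C@H](C)CCC[C@H](C)CCCC(C)C)C=C2 | intermediate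
17 | (2S)-2,5,8-trimethyl-2-[(4R,8R)-4,8,12-trimethyltridecyl]-2H-chromen-6-ol | Cc1cc(O)c(C)c2c1O[C@@](C)(CCC[C@H](C)CCC[C@H](C)CCCC(C)C)C=C2 | target

Total step count: 9. Longest linear sequence: 7 steps (steps 1, 2, 3, 4, 5, 8, 9).

Steps most likely to fail

Step 8.
- **What may go wrong:**
  - Beta-hydride transfer from the isobutyl groups may hydrometalate the terminal alkene of 10 instead of alkylating it.
  - Facial selectivity at C4' may be incomplete.
  - The Lewis-acidic alane medium may open the allylic C2–O1 bond of the pyran ring.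
- **Fallback:** it sets out from 10 and 13 and comes back at 16. It forms the same C4'–C5' bond by a stereospecific substitution instead of a catalyst-controlled insertion. Wacker–Tsuji oxidation of 10 (PdCl2, CuCl, O2, DMF/H2O) should give the methyl ketone F1. Reduction with an (R)-selective alcohol dehydrogenase (NADP+ recycled with iPrOH) should give the (R)-carbinol F2. TsCl/pyridine should then give the secondary tosylate F3. In parallel, hydrozirconation of 13 with Cp2Zr(H)Cl followed by NBS should give the primary bromide F4. Magnesium in THF converts it into the Grignard reagent F5. Cross-coupling of F3 with F5 (catalytic CuI, TMEDA, LiOMe, THF, 0 °C) is an SN2 process with inversion, so the (R)-tosylate should deliver 4'R in 16.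

Step 4.
- **What may go wrong:**
  - Thiiranium formation may show poor facial selectivity on this trisubstituted alkene.
  - Sulfenylation of the electron-rich arene may compete.
  - Proton-catalysed hydroalkoxylation without sulfur transfer may compete.
- **Fallback:** it sets out from 7 and comes back at 10, bypassing steps 4 and 5. It replaces asymmetric cyclisation by racemic ring formation and resolution. DDQ in toluene should dehydrogenate 7 to the vinyl ortho-quinone methide. Oxa-6π electrocyclisation of that species should give the racemic chromene F6. Preparative chromatography on a polysaccharide chiral stationary phase then separates 10 from the (R)-chromene F7.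

Step 2.
- **What may go wrong:**
  - Over-allylation may occur.
  - Acid-induced ring closure of the product onto its own alkene may occur.
  - The pendant vinyl group may capture the allyl cation.
  - Alkene geometry may be partly lost.
- **Fallback:** it sets out from 4 and 5 and comes back at 7, bypassing step 3. It replaces the cationic alkylation by an SN2 C-allylation of a phenoxide. PBr3 in Et2O at 0 °C should convert 4 into the allylic bromide F8. TBSCl (1 equiv) and imidazole should convert 5 into the mono-silyl ether F9. The sodium phenoxide of F9 (NaH, toluene), as a tight ion pair in the non-polar solvent, should be alkylated by F8 at its only free ortho carbon. The E geometry should be retained, giving 7.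

Further compounds
F1 | step 8 | methyl ketone, 5-[(2S)-6-{[tert-butyl(dimethyl)silyl]oxy}-2,5,8-trimethyl-2H-chromen-2-yl]pentan-2-one | Cc1cc(O[Si](C)(C)C(C)(C)C)c(C)c2c1O[C@@](C)(CCCC(C)=O)C=C2
F2 | step 8 | (R)-carbinol, (2R)-5-[(2S)-6-{[tert-butyl(dimethyl)silyl]oxy}-2,5,8-trimethyl-2H-chromen-2-yl]pentan-2-ol | Cc1cc(O[Si](C)(C)C(C)(C)C)c(C)c2c1O[C@@](C)(CCC[C@@H](C)O)C=C2
F3 | step 8 | secondary tosylate, (2R)-5-[(2S)-6-{[tert-butyl(dimethyl)silyl]oxy}-2,5,8-trimethyl-2H-chromen-2-yl]pentan-2-yl 4-methylbenzenesulfonate | Cc1cc(O[Si](C)(C)C(C)(C)C)c(C)c2c1O[C@@](C)(CCC[C@@H](C)OS(=O)(=O)c3ccc(C)cc3)C=C2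
F4 | step 8 | primary bromide, (4R)-1-bromo-4,8-dimethylnonane | BrCCC[C@H](C)CCCC(C)C
F5 | step 8 | Grignard reagent, [(4R)-4,8-dimethylnonyl]magnesium bromide | Br[Mg]CCC[C@H](C)CCCC(C)C
F6 | step 4 | racemic chromene, rac-tert-butyl(dimethyl){[2,5,8-trimethyl-2-(pent-4-en-1-yl)-2H-chromen-6-yl]oxy}silane | Cc1cc(O[Si](C)(C)C(C)(C)C)c(C)c2c1OC(C)(CCCC=C)C=C2
F7 | step 4 | (R)-chromene, tert-butyl(dimethyl){[(2R)-2,5,8-trimethyl-2-(pent-4-en-1-yl)-2H-chromen-6-yl]oxy}silane | Cc1cc(O[Si](C)(C)C(C)(C)C)c(C)c2c1O[C@](C)(CCCC=C)C=C2
F8 | step 2 | allylic bromide, (2E)-1-bromo-3-methylocta-2,7-diene | BrC/C=C(\C)CCCC=C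
F9 | step 2 | mono-silyl ether, 4-{[tert-butyl(dimethyl)silyl]oxy}-2,5-dimethylphenol | Cc1cc(O[Si](C)(C)C(C)(C)C)c(C)cc1O
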